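**Retrosynthetic overview**
- Target phenol ⇒ (rearomatisation, loss of MeOH) a 5‑heptadecyl‑4,4‑dimethoxycyclohexenone.
- That enone ⇒ (C(sp3)–C(ring) bond, the proposed new step) a quinone monoketal plus a heptadecyl radical from stearic acid (C18 acid gives the C17 chain by loss of CO2).
- Quinone monoketal ⇒ (oxidative dearomatisation) 3,4‑dimethoxyphenol.
- Rings: no ring is built. The one benzene ring is bought, dearomatised, alkylated at the future C3, and re‑formed in the last step.

Assumption: the target is achiral (no stereocentre, no stereogenic double bond), so "single enantiomer" needs no stereocontrol. The only stereocentre on the way (C5 of 4) is racemic and is erased in step 3.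

**Route**

Step 1
Reactants: 1 3,4‑dimethoxyphenol
Product: 2 3,4,4‑trimethoxycyclohexa‑2,5‑dien‑1‑one
Conditions: PhI(OAc)2 (1.1 equiv), MeOH, 0 °C to rt, 30 min; NaHCO3 work‑up
Reagents that add atoms: methanol, CO
Why: Hypervalent‑iodine oxidative dearomatisation of a p‑alkoxyphenol; MeOH traps the phenoxenium ion at the methoxy‑bearing para carbon to give the quinone monoketal, and no stereocentre is formed.

Step 2
Reactants: 2 3,4,4‑trimethoxycyclohexa‑2,5‑dien‑1‑one; 3 octadecanoic acid (stearic acid)
Product: 4 rac‑5‑heptadecyl‑3,4,4‑trimethoxycyclohex‑2‑en‑1‑one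
Conditions: 3 (1.5 equiv), [Ir(dF(CF3)ppy)2(dtbbpy)]PF6 (1 mol%), K2HPO4 (1.0 equiv), DMF/PhCF3 3:1 (0.1 M), Ar, 450 nm LEDs, 30 °C, 24 h
Reagents that add atoms: none
Why: Proposed new method: a photoredox decarboxylative Giese addition with a quinone monoketal as the radical acceptor, in which excited Ir(III) oxidises stearate, loss of CO2 gives the nucleophilic heptadecyl radical, this adds to C5 of 2 (the only unsubstituted enone β‑carbon; C3 is a methoxy‑bearing, deactivated vinylogous‑ester carbon), and the α‑keto radical is reduced by Ir(II) to the enolate and protonated, so the cycle is redox‑neutral; the closest known reaction types are the photoredox decarboxylative conjugate addition of carboxylic acids to simple enones and the organocuprate 1,4‑addition to quinone monoketals; the new C5 stereocentre forms racemic and is removed in step 3.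

Step 3
Reactants: 4 rac‑5‑heptadecyl‑3,4,4‑trimethoxycyclohex‑2‑en‑1‑one
Product: 6 3‑heptadecyl‑4,5‑dimethoxyphenol, via dienone 5 (not isolated)
Conditions: CSA (10 mol%), 4 Å MS, dry CH2Cl2, 0 °C to rt, 1 h
Reagents that add atoms: none
Why: Acid‑catalysed ketal ionisation and E1 loss of MeOH give the cyclohexa‑2,4‑dienone, which tautomerises to the phenol (aromatisation‑driven elimination/keto–enol tautomerisation); anhydrous acid avoids ketal hydrolysis, and the C5 stereocentre is erased.

**Compound list**
1 | 3,4‑dimethoxyphenol | COc1ccc(O)cc1OC | starting material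
2 | 3,4,4‑trimethoxycyclohexa‑2,5‑dien‑1‑one | COC1=CC(=O)C=CC1(OC)OC | intermediate
3 | octadecanoic acid (stearic acid) | CCCCCCCCCCCCCCCCCC(=O)O | starting material
4 | rac‑5‑heptadecyl‑3,4,4‑trimethoxycyclohex‑2‑en‑1‑one (racemic at C5) | CCCCCCCCCCCCCCCCCC1CC(=O)C=C(OC)C1(OC)OC | intermediate
5 | 5‑heptadecyl‑3,4‑dimethoxycyclohexa‑2,4‑dien‑1‑one | CCCCCCCCCCCCCCCCCC1=C(OC)C(OC)=CC(=O)C1 | intermediate
6 | 3‑heptadecyl‑4,5‑dimethoxyphenol | CCCCCCCCCCCCCCCCCc1cc(O)cc(OC)c1OC | target

**Totals**
Total step count: 3. Longest linear sequence: 3 (1 → 2 → 4 → 6).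

**Steps most likely to fail, with fallbacks**

Step 2 (the proposed new reaction) is the most likely to fail. The primary radical may add slowly next to the ketal carbon, and the dienone may suffer reductive fragmentation back to 1 or sensitised photorearrangement. The fallback uses known chemistry, sets out from 2 and comes back at 4. 1‑Bromoheptadecane F3 is converted with Mg turnings in THF into heptadecylmagnesium bromide F4. F4 (1.3 equiv) is added to 2 in THF at −78 to −40 °C with CuBr·SMe2 (10 mol%), a copper‑catalysed 1,4‑addition of a Grignard reagent to the unsubstituted enone arm of the quinone monoketal. Quenching with aqueous NH4Cl gives 4, which continues with step 3.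

Step 3 is second. Adventitious water could hydrolyse the ketal instead of eliminating MeOH, which would give the 4‑hydroxy compound rather than the 4‑methoxy compound. The fallback sets out from 4 and comes back at 6, and it uses that hydrolysis deliberately. Aqueous HCl in THF under Ar converts 4 into 5‑heptadecyl‑3‑methoxycyclohex‑2‑ene‑1,4‑dione F5, which tautomerises in the same flask to 2‑heptadecyl‑6‑methoxybenzene‑1,4‑diol F6. TIPSCl and imidazole in DMF silylate only the unhindered 4‑OH to give 2‑heptadecyl‑6‑methoxy‑4‑[(triisopropylsilyl)oxy]phenol F7. MeI and K2CO3 in acetone methylate the remaining hindered OH to give (3‑heptadecyl‑4,5‑dimethoxyphenoxy)triisopropylsilane F8. TBAF in THF then releases 6.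

Step 1 is third. Over‑oxidation to 2‑methoxy‑1,4‑benzoquinone or acid‑induced decomposition of 2 on isolation are the likely problems. The fallback sets out from 1 and comes back at 2. MeI and K2CO3 in acetone convert 1 into 1,2,4‑trimethoxybenzene F1. Anodic oxidation (Pt anode, 1% KOH in MeOH, 0 °C, constant current) gives the quinone bisketal 1,3,3,6,6‑pentamethoxycyclohexa‑1,4‑diene F2. Regioselective monohydrolysis (aqueous AcOH in acetone, 0 °C) cleaves the ketal whose cation is stabilised by the methoxy‑vinyl group and delivers the vinylogous ester 2.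

**Further compounds**
F1 | step 1 | 1,2,4‑trimethoxybenzene | COc1ccc(OC)c(OC)c1
F2 | step 1 | 1,3,3,6,6‑pentamethoxycyclohexa‑1,4‑diene | COC1=CC(OC)(OC)C=CC1(OC)OC
F3 | step 2 | 1‑bromoheptadecane | CCCCCCCCCCCCCCCCCBr
F4 | step 2 | heptadecylmagnesium bromide | CCCCCCCCCCCCCCCCC[Mg]Br
F5 | step 3 | 5‑heptadecyl‑3‑methoxycyclohex‑2‑ene‑1,4‑dione | CCCCCCCCCCCCCCCCCC1CC(=O)C=C(OC)C1=O
F6 | step 3 | 2‑heptadecyl‑6‑methoxybenzene‑1,4‑diol | CCCCCCCCCCCCCCCCCc1cc(O)cc(OC)c1O
F7 | step 3 | 2‑heptadecyl‑6‑methoxy‑4‑[(triisopropylsilyl)oxy]phenol | CCCCCCCCCCCCCCCCCc1cc(O[Si](C(C)C)(C(C)C)C(C)C)cc(OC)c1O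
F8 | step 3 | (3‑heptadecyl‑4,5‑dimethoxyphenoxy)triisopropylsilane | CCCCCCCCCCCCCCCCCc1cc(O[Si](C(C)C)(C(C)C)C(C)C)cc(OC)c1OC
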